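All runs come from a simulation on assumed constants.

The vessel is closed and stirred, at constant volume and temperature; Qa and Qb go in, and I read Qd and Qa over time.

the same everywhere: Qa 0.80 M

| run | Qb | remark | time |
|---|---|---|---|
| Tuesday's | 1.9 equiv | run made earlier |  |
| Saturday's | 1.7 equiv | run made earlier |  |
| Wednesday's | 2.5 equiv | run made earlier |  |
| ash | 1.50 equiv |  | 25 h |
| oak | 2.20 equiv |  | 25 h |

- Tuesday's (time / h: Qd / %, Qa / %): 2.50: 27.1, 29.7; 5.00: 23.7, 25.9; 8.00: 22.1, 23.9; 10.0: 20.3, 21.8; 12.0: 20.3, 18.4
- Saturday's (time / h: Qd / %, Qa / %): 1.00: 28.9, 38.0; 3.00: 25.6, 33.7; 6.00: 24.2, 29.2; 8.00: 21.0, 26.2; 12.0: 20.6, 22.5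
- Wednesday's (time / h: Qd / %, Qa / %): 1.00: 31.4, 26.8; 2.00: 27.3, 24.1; 4.00: 26.4, 21.0; 6.00: 23.2, 17.2; 12.0: 17.7, 13.8

(readings scatter by 1 percentage point)

- which of the two there is more of at the end, ash (Qd / Qg)
- which of the two there is more of at the end, oak (Qd / Qg)
- amount of Qd at the end, in percent of the Qa charged, ash
- amount of Qd at the end, in percent of the Qa charged, oak

- the numbers in the tables scatter with a standard deviation of 1 percentage point

1. I follow one Qd and ask its chance per hour of going. Saturday's run gives 0.0308 h⁻¹. Held steady from Saturday's last reading, that leaves 13.8% at 25 h.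

2. But the chance may not be steady. In Saturday's run it reads 0.0355 h⁻¹ up to 6.00 h and 0.0268 h⁻¹ after, so the later figure is lower. The scatter could produce that difference, yet Wednesday's run leans the same way.

3. So I assume the chance shrinks in step with Qd. Then one over the Qd fraction rises in a straight line. Saturday's run gives 0.127 h⁻¹. This hourly rise of one over the Qd fraction is my climb, an apparent second-order rate constant.

4. Objection: ash holds less Qb than Saturday's run. Tuesday's climb is 0.130 h⁻¹, level with Saturday's, so I keep Saturday's for ash. Starting ash from Saturday's last reading, I reckon 15.4% of Qd for ash.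

5. Objection: Wednesday's climb is 0.224 h⁻¹, larger. But oak lies midway between Tuesday's and Wednesday's charges, so I average their last readings and climbs. For oak I reckon 13.2% of Qd.

6. At Saturday's last reading, 56.9% is neither Qa nor Qd, more than the Qd. I commit to Qg as the larger in both flasks, though I cannot see how much of that is Qg.

The forecast says Qg for ash and Qg for oak, with Qd at 16.5% and 13%, on the ground of “a fast exchange that nearly equilibrates”. Its Qd for ash is more than my reckoning, and its Qd for oak is less than mine.

    Qa + Qb ⇌ Qc + Qd (K = 0.730, k = 6.90 M⁻¹ h⁻¹)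
    Qc + Qd → Qg (k = 0.190 M⁻¹ h⁻¹)
    Qd ⇌ Qf (K = 0.550, k = 0.380 h⁻¹)
    Qd + Qb ⇌ Qc + Qe (K = 0.610, k = 11.0 M⁻¹ h⁻¹)

Ash gives Qd 15.3% against Qg 47.2%, and oak gives Qd 13.1% against Qg 54.1%, so the forecast's four answers stand. Oak's Qd lies 6 points from that value when read at 11.8 h or at 53.2 h. The neighbour is ash with the same amounts, read at 2.5 d. Carrying the climb onward from ash's 15.3% gives 9.11% of Qd, and that flask holds 8.67%.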